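A catalyst charged at 10 µM cannot clear 0.010 M of substrate in fewer than 1000 turnovers, so the question is how fast one catalyst turns.

| setting | alder | cedar | flask |
|---|---|---|---|
| substrate | 0.010 M | 0.010 M | 0.010 M |
| reagent | 0.025 M (fed, over 6.0 min) | 0.025 M (fed, over 6.0 min) | 0.0250 M (fed, over 6.0 min) |
| scavenger | 0.010 M | 0.022 M | 0.0150 M |
| free catalyst | 10 µM | 10 µM | 10 µM |
| remark | run made earlier | run made earlier |  |
| time |  |  | 12 min |

- alder (time / min: substrate / %, product / %): 0.833: 97, 2; 1.33: 97, 2; 2.50: 89, 13; 5.00: 62, 34; 10.0: 15, 84
- cedar (time / min: substrate / %, product / %): 2.00: 93, 7; 4.00: 75, 24; 6.00: 52, 49; 8.00: 30, 68; 10.0: 16, 89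

(each reading ± 1.5 percentage points)

- for released group the idle adduct is counted in
- on the list of suspects stand: catalyst intermediate C <-> free catalyst + product; scavenger + released group -> scavenged by-product; reagent + catalyst intermediate A <-> catalyst intermediate B; reagent + released group <-> idle adduct; catalyst intermediate B -> released group + catalyst intermediate C; substrate + free catalyst -> catalyst intermediate A
- the earlier runs do not show how much of reagent is bound; that part of a forecast is a guess

* part of the substrate that has reacted at 12 min
* share of the unused reagent that is free and not bound as idle adduct, at 12 min

The end point is plain: substrate is the limiting reagent, 0.010 M against 0.0250 M of reagent, so the flask heads for product. The substrate converted per catalyst charged and per minute over the steepest stretch of the cedar readings, from 4.00 min to 8.00 min, is the top turnover frequency; it reads 113 min⁻¹, with the scatter of its readings.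

Two versions of the flask can be solved in the head. Held at that frequency throughout, the substrate lasts 8.89 min, which is less than 12 min, so this version leaves none. With the same starting rate falling in step with substrate, a first-order decay, 25.9 % remains. Cedar at 10.0 min shows 16 % left, between none and the 32.5 % of the decay. Taking the same proportion of the decay curve for the flask, whose scavenger lies between those of alder and cedar, this reckoning gives 87.2 % reacted. The runs do not show how much reagent is bound, so any free share is a guess.

The forecast gives 92 % reacted, more than this reckoning, and 90 % free, holding that “free released group stays low and little adduct should form”.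

The flask gives 92.9 % reacted and 98.5 % free; at the turnover frequency read from cedar, that much substrate amounts to 8.22 min of turnover, less than the 12 min elapsed.

    catalyst intermediate C ⇌ free catalyst + product (K = 0.00660 M, k = 150 s⁻¹)
    scavenger + released group → scavenged by-product (k = 87.0 M⁻¹ s⁻¹)
    reagent + catalyst intermediate A ⇌ catalyst intermediate B (K = 23.0 M⁻¹, k = 210 M⁻¹ s⁻¹)
    reagent + released group ⇌ idle adduct, settled at all times (K = 1200 M⁻¹)
    catalyst intermediate B → released group + catalyst intermediate C (k = 29.0 s⁻¹)
    substrate + free catalyst → catalyst intermediate A (k = 2400 M⁻¹ s⁻¹)

At 12.0 min in the flask, by the forward rate alone of the step joining reagent to catalyst intermediate A, that intermediate has a half-life of 0.21 s and reagent one of 25 min. At that moment in the flask, 62 % of the reagent charge, 0.0155 M, stands unbound beside 2.32 × 10⁻⁴ M of idle adduct, which is far less.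

In a neighbour of the flask, the same recipe but with 0.040 M of substrate, the top turnover frequency held for 12 min gives 33.9 % reacted; the computed neighbour gives 31.7 %.

The readings stem from a simulated flask with constants of no real substance, and the scatter is random.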